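**Strategy.** Cedrane numbering: ring A = C1–C2–C3–C4–C5, ring B = C1, C5, C6, C7, C11, ring C = C1, C10, C9, C8, C7, C11. Everything rests on disconnecting C4–C5 and C6–C7 back to a ring C cyclohexadiene whose quaternary C1 carries an iodoalkyl arm (C2–C4) and an enal arm (C5=C6). The key step, a tin hydride radical cascade, closes ring A by forming C4–C5 and then ring B by forming C6–C7. It exploits that C1 is common to all three rings and that C7 is the electron-rich terminus of a ring C siloxydiene; DDQ then returns the enone. A chirality-transferring Claisen rearrangement sets C1 and C2 first.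

Key step: step 10

Assumption: the 2-(alkoxymethylidene) ketone formed in the Mitsunobu step reacts as its (E) isomer (alkoxy anti to the ring carbonyl) through a chair transition state.

**Route**

Step 1
Reactants: 1 3-oxocyclohex-1-ene-1-carboxylic acid
Product: 2 2-(trimethylsilyl)ethyl 3-oxocyclohex-1-ene-1-carboxylate
Conditions: 2-(trimethylsilyl)ethanol, EDC·HCl, DMAP (cat.), CH2Cl2, 0 °C to rt
Reagents that add atoms: 2-(trimethylsilyl)ethanol C[Si](C)(C)CCO
Why: Carbodiimide (Steglich) esterification installs a fluoride-labile ester on the future C15 carboxyl that should survive the later base, radical, hydride and ozone steps.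

Step 2
Reactants: 2 2-(trimethylsilyl)ethyl 3-oxocyclohex-1-ene-1-carboxylate; 3 2,2,2-trifluoroethyl formate
Product: 4 enolised 4-formyl ketone (hydroxymethylidene ketone)
Conditions: LiN(SiMe3)2, THF, −78 °C; then 3, −78 to 0 °C; aq. HCl
Reagents that add atoms: none
Why: Kinetic α′-deprotonation of the enone at C1 followed by Claisen-type C-formylation with the activated formate should give the enolised β-keto aldehyde that carries the future C5.

Step 3
Reactants: 5 (S)-but-3-yn-2-ol; 6 oxirane
Product: 7 (S)-hex-3-yne-2,6-diol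
Conditions: LiNH2 (2.2 equiv), liq. NH3, −33 °C; then 6; NH4Cl
Reagents that add atoms: none
Why: The alkoxide–acetylide dianion opens oxirane at the acetylide carbon (epoxide alkynylation) without touching the carbinol stereocentre.

Step 4
Reactants: 7 (S)-hex-3-yne-2,6-diol
Product: 8 (S,Z)-hex-3-ene-2,6-diol
Conditions: H2 (1 atm), Pd/CaCO3 poisoned with Pb(OAc)2 (Lindlar catalyst), quinoline, EtOAc, rt
Reagents that add atoms: none
Why: Lindlar semihydrogenation adds H2 syn to the alkyne and should stop at the (Z)-alkene.

Step 5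
Reactants: 8 (S,Z)-hex-3-ene-2,6-diol
Product: 9 (S,Z)-6-iodohex-3-en-2-ol
Conditions: PPh3, I2, imidazole, CH2Cl2, 0 °C
Reagents that add atoms: iodine II
Why: Appel-type iodination should be selective for the unhindered primary hydroxyl over the secondary allylic one at 0 °C.

Step 6
Reactants: 4 enolised 4-formyl ketone; 9 (S,Z)-6-iodohex-3-en-2-ol
Product: 10 (E)-alkoxymethylidene ketone with (R,Z)-6-iodohex-3-en-2-yl ether group
Conditions: PPh3, DIAD, THF, 0 °C to rt
Reagents that add atoms: none
Why: Mitsunobu O-alkylation of the acidic enol by the secondary alcohol proceeds by SN2 displacement with inversion and should give the (R)-configured allyl vinyl ether.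

Step 7
Reactants: 10 (E)-alkoxymethylidene ketone
Product: 11 (R)-4-formyl-4-[(R,E)-1-iodohex-4-en-3-yl] enone ester
Conditions: PhMe, 110 °C, sealed tube
Reagents that add atoms: none
Why: The Claisen [3,3] rearrangement should pass through a chair transition state with the carbinol methyl equatorial and the (Z)-alkene substituent axial, so that chirality is transferred from the ether carbon to C1 and C2 while the C1–C2 bond, the quaternary centre and the C1 formyl group (C5) are formed together.

Step 8
Reactants: 11 quaternary keto aldehyde; 12 2-(triphenyl-λ5-phosphanylidene)propanal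
Product: 13 (E)-α-methyl enal
Conditions: PhH, 40 °C
Reagents that add atoms: none
Why: Wittig olefination with the stabilised ylide converts the C5 aldehyde into the (E)-2-methyl enal, the radical acceptor that carries C5, C6, the C6 methyl and the future CH2OH carbon.

Step 9
Reactants: 13 (E)-α-methyl enal
Product: 14 ring C 2-siloxydiene (TBS dienol ether)
Conditions: TBSOTf, Et3N, CH2Cl2, −78 to 0 °C
Reagents that add atoms: tert-butyldimethylsilyl trifluoromethanesulfonate CC(C)(C)[Si](C)(C)OS(=O)(=O)C(F)(F)F
Why: Soft enolisation of the enone, which has no α′-hydrogen, can only occur by γ-deprotonation at C7 and should give the C10(OTBS)=C9–C8=C7 silyl dienol ether.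

Step 10
Reactants: 14 ring C 2-siloxydiene
Product: 16 tricyclic enone aldehyde, via tricyclic silyl enol ether 15 (not isolated)
Conditions: Bu3SnH (1.2 equiv, syringe pump), AIBN (cat.), PhH (0.01 M), 80 °C; then DDQ, 2,4,6-collidine, rt
Reagents that add atoms: none
Why: Bu3Sn• abstracts iodine from C4 and the primary radical closes ring A by 5-exo-trig Giese addition to C5 of the enal, the resulting electrophilic tertiary α-formyl radical at C6 then closes ring B by 5-exo-trig addition to C7, the terminus of the electron-rich ring C siloxydiene, and the siloxyallyl radical takes hydrogen from Bu3SnH at C8 (the carbon remote from oxygen, as in radical 1,4-reduction of enones) to give silyl enol ether 15, which DDQ dehydrogenates to the C8=C9 enone. The closest known reaction types are tin hydride tandem 5-exo/5-exo radical cyclisations and the DDQ oxidation of silyl enol ethers to enones. C5 is set in the first closure by a chair-like transition state in which the bulkier siloxy-bearing arm (C10) of C1 is pseudo-equatorial and the C2 propenyl group ends cis to the new C5–C6 bond, the only arrangement from which the C6 radical can reach C7, so that C7 follows from the bridging geometry. C6 is set in the second closure, where the methyl group should prefer the open exo position (syn to C11) and the smaller formyl group the endo position over the diene. The step needs 5-exo attack on the enal to outrun 6-exo attack of the C4 radical on C7 and both cyclisations to outrun hydrogen transfer, which the 5-exo rate advantage, the quaternary C1 and slow addition of Bu3SnH at high dilution should secure.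

Step 11
Reactants: 16 tricyclic enone aldehyde
Product: 17 tricyclic diol (C10 endo-OH and C6 CH2OH)
Conditions: NaBH4, CeCl3·7H2O, MeOH, −40 to 0 °C
Reagents that add atoms: none
Why: Luche 1,2-reduction should deliver hydride to the C10 ketone from the exo face (axial attack anti to the C1–C5 bond) to give the equatorial allylic alcohol, while NaBH4 reduces the non-enolisable C6 formyl group to CH2OH in the same pot.

Step 12
Reactants: 17 tricyclic diol
Product: 18 C6 CH2OTBS ether with free C10–OH
Conditions: TBSCl, imidazole, CH2Cl2, 0 °C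
Reagents that add atoms: tert-butyldimethylsilyl chloride CC(C)(C)[Si](C)(C)Cl
Why: Silylation should be selective for the primary alcohol over the hindered secondary allylic C10–OH next to the quaternary C1.

Step 13
Reactants: 18 C6 CH2OTBS ether
Product: 19 C2 aldehyde with free C10–OH
Conditions: O3, CH2Cl2, −78 °C; then PPh3
Reagents that add atoms: ozone [O-][O+]=O
Why: Ozonolysis should cleave the electron-rich propenyl group far faster than the electron-poor C8=C9 enoate and so unveil the C12 aldehyde without touching the C2 stereocentre.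

Step 14
Reactants: 20 heptane-1,7-diol
Product: 21 7-[(tert-butyldimethylsilyl)oxy]heptan-1-ol
Conditions: NaH (1 equiv), THF; then TBSCl, 0 °C to rt
Reagents that add atoms: tert-butyldimethylsilyl chloride CC(C)(C)[Si](C)(C)Cl
Why: Monosilylation of the symmetrical diol through its monosodium alkoxide desymmetrises the chain.

Step 15
Reactants: 21 7-[(tert-butyldimethylsilyl)oxy]heptan-1-ol
Product: 22 7-[(tert-butyldimethylsilyl)oxy]heptanal
Conditions: TEMPO (cat.), PhI(OAc)2, CH2Cl2, rt
Reagents that add atoms: none
Why: Oxoammonium (TEMPO) oxidation of the primary alcohol should stop at the aldehyde.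

Step 16
Reactants: 23 9-bromononanoic acid
Product: 24 (8-carboxyoctyl)triphenylphosphonium bromide
Conditions: PPh3, MeCN, reflux
Reagents that add atoms: triphenylphosphine c1ccc(cc1)P(c1ccccc1)c1ccccc1
Why: SN2 quaternisation of the phosphine by the primary bromide gives the Wittig salt.

Step 17
Reactants: 24 (8-carboxyoctyl)triphenylphosphonium bromide; 22 7-[(tert-butyldimethylsilyl)oxy]heptanal
Product: 25 (Z)-16-[(tert-butyldimethylsilyl)oxy]hexadec-9-enoic acid
Conditions: NaN(SiMe3)2 (2.1 equiv), THF, −78 °C; then 22; aq. HCl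
Reagents that add atoms: none
Why: The Wittig reaction of the unstabilised carboxylate ylide under lithium-free conditions should give the (Z)-alkene under kinetic control.

Step 18
Reactants: 19 C2 aldehyde with free C10–OH; 25 (Z)-16-[(tert-butyldimethylsilyl)oxy]hexadec-9-enoic acid
Product: 26 fully protected target
Conditions: 2,4,6-Cl3C6H2COCl, Et3N, THF; then 19, DMAP, PhMe, rt
Reagents that add atoms: none
Why: Yamaguchi esterification acylates the hindered C10–OH with retention of configuration under conditions mild enough for the α-branched aldehyde.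

Step 19
Reactants: 26 fully protected target
Product: 27 target CNP0148862.2
Conditions: Bu4NF, AcOH, THF, 0 °C to rt
Reagents that add atoms: none
Why: Buffered fluoride should remove both TBS ethers and the 2-(trimethylsilyl)ethyl ester (fluoride-induced β-elimination of ethene) without cleaving the C10 ester or epimerising C2.

**Compound list**

1 | 3-oxocyclohex-1-ene-1-carboxylic acid | O=C1C=C(C(=O)O)CCC1 | starting material
2 | 2-(trimethylsilyl)ethyl 3-oxocyclohex-1-ene-1-carboxylate | O=C1C=C(C(=O)OCC[Si](C)(C)C)CCC1 | intermediate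
3 | 2,2,2-trifluoroethyl formate | O=COCC(F)(F)F | starting material
4 | 2-(trimethylsilyl)ethyl (Z)-4-(hydroxymethylidene)-3-oxocyclohex-1-ene-1-carboxylate (enol of the 4-formyl ketone) | O/C=C1/CCC(C(=O)OCC[Si](C)(C)C)=CC1=O | intermediate
5 | (S)-but-3-yn-2-ol | C[C@H](O)C#C | starting material
6 | oxirane | C1CO1 | starting material
7 | (S)-hex-3-yne-2,6-diol | C[C@H](O)C#CCCO | intermediate
8 | (S,Z)-hex-3-ene-2,6-diol | C[C@H](O)/C=C\CCO | intermediate
9 | (S,Z)-6-iodohex-3-en-2-ol | C[C@H](O)/C=C\CCI | intermediate
10 | 2-(trimethylsilyl)ethyl (E)-4-({[(R,Z)-6-iodohex-3-en-2-yl]oxy}methylidene)-3-oxocyclohex-1-ene-1-carboxylate | C[C@@H](O/C=C1\CCC(C(=O)OCC[Si](C)(C)C)=CC1=O)/C=C\CCI | intermediate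
11 | 2-(trimethylsilyl)ethyl (R)-4-formyl-4-[(R,E)-1-iodohex-4-en-3-yl]-3-oxocyclohex-1-ene-1-carboxylate | O=C1C=C(C(=O)OCC[Si](C)(C)C)CC[C@]1(C=O)[C@@H](/C=C/C)CCI | intermediate
12 | 2-(triphenyl-λ5-phosphanylidene)propanal | CC(C=O)=P(c1ccccc1)(c1ccccc1)c1ccccc1 | starting material
13 | 2-(trimethylsilyl)ethyl (R)-4-[(R,E)-1-iodohex-4-en-3-yl]-4-[(E)-2-methyl-3-oxoprop-1-en-1-yl]-3-oxocyclohex-1-ene-1-carboxylate | O=C1C=C(C(=O)OCC[Si](C)(C)C)CC[C@]1(/C=C(\C)C=O)[C@@H](/C=C/C)CCI | intermediate
14 | 2-(trimethylsilyl)ethyl (R)-5-[(tert-butyldimethylsilyl)oxy]-4-[(R,E)-1-iodohex-4-en-3-yl]-4-[(E)-2-methyl-3-oxoprop-1-en-1-yl]cyclohexa-1,5-diene-1-carboxylate | CC(C)(C)[Si](C)(C)OC1=CC(C(=O)OCC[Si](C)(C)C)=CC[C@]1(/C=C(\C)C=O)[C@@H](/C=C/C)CCI | intermediate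
15 | tricyclic TBS enol ether: cedrane skeleton with C10 OTBS, C9=C10, C8–H ester (either C8 epimer), C6 CH3 exo and CHO endo, C2 (E)-prop-1-enyl; C1, C2, C5, C6, C7 as in the target | C[C@@]1(C=O)[C@H]2C[C@@]3(C(O[Si](C)(C)C(C)(C)C)=CC2C(=O)OCC[Si](C)(C)C)[C@@H](/C=C/C)CC[C@@H]13 | intermediate
16 | tricyclic enone aldehyde: C10 ketone, C8=C9, C15 2-(trimethylsilyl)ethyl ester, C6 CH3 exo and CHO endo, C2 (E)-prop-1-enyl | C[C@@]1(C=O)[C@H]2C[C@@]3(C(=O)C=C2C(=O)OCC[Si](C)(C)C)[C@@H](/C=C/C)CC[C@@H]13 | intermediate
17 | tricyclic diol: C10 endo (equatorial) OH, C6 endo CH2OH, C2 (E)-prop-1-enyl | C[C@@]1(CO)[C@H]2C[C@@]3([C@@H](O)C=C2C(=O)OCC[Si](C)(C)C)[C@@H](/C=C/C)CC[C@@H]13 | intermediate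
18 | C6 CH2OTBS ether of 17 with free C10–OH | C[C@@]1(CO[Si](C)(C)C(C)(C)C)[C@H]2C[C@@]3([C@@H](O)C=C2C(=O)OCC[Si](C)(C)C)[C@@H](/C=C/C)CC[C@@H]13 | intermediate
19 | C2 aldehyde (C12 = CHO) with C6 CH2OTBS and free C10–OH | C[C@@]1(CO[Si](C)(C)C(C)(C)C)[C@H]2C[C@@]3([C@@H](O)C=C2C(=O)OCC[Si](C)(C)C)[C@@H](C=O)CC[C@@H]13 | intermediate
20 | heptane-1,7-diol | OCCCCCCCO | starting material
21 | 7-[(tert-butyldimethylsilyl)oxy]heptan-1-ol | OCCCCCCCO[Si](C)(C)C(C)(C)C | intermediate
22 | 7-[(tert-butyldimethylsilyl)oxy]heptanal | O=CCCCCCCO[Si](C)(C)C(C)(C)C | intermediate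
23 | 9-bromononanoic acid | OC(=O)CCCCCCCCBr | starting material
24 | (8-carboxyoctyl)triphenylphosphonium bromide | OC(=O)CCCCCCCC[P+](c1ccccc1)(c1ccccc1)c1ccccc1.[Br-] | intermediate
25 | (Z)-16-[(tert-butyldimethylsilyl)oxy]hexadec-9-enoic acid | OC(=O)CCCCCCC/C=C\CCCCCCO[Si](C)(C)C(C)(C)C | intermediate
26 | fully protected target: C10 ester of 19 with 25 (two TBS ethers, 2-(trimethylsilyl)ethyl ester) | C[C@@]1(CO[Si](C)(C)C(C)(C)C)[C@H]2C[C@@]3([C@@H](OC(=O)CCCCCCC/C=C\CCCCCCO[Si](C)(C)C(C)(C)C)C=C2C(=O)OCC[Si](C)(C)C)[C@@H](C=O)CC[C@@H]13 | intermediate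
27 | CNP0148862.2 | C[C@@]1(CO)[C@H]2C[C@@]3([C@@H](OC(=O)CCCCCCC/C=C\CCCCCCO)C=C2C(=O)O)[C@@H](C=O)CC[C@@H]13 | target

**Step count.** Total: 19 steps. Longest linear sequence: 13 steps (steps 3–13, 18 and 19, from (S)-but-3-yn-2-ol).

**Steps most likely to fail**

Step 10. Hydrogen transfer may reach the tertiary C6 radical before it closes ring B, the C4 radical may attack the dienoate terminus C7 in a 6-exo mode, or facial selectivity at C6 may be poor. The fallback sets out from 13 and separates the two ring closures. Bu3SnH/AIBN on enone 13, which has no siloxydiene, should give only the C4–C5 closure with reduction of the C6 radical, giving the spiro aldehyde F1. Amine-catalysed α-selenenylation with N-(phenylselanyl)phthalimide then gives the tertiary α-phenylselanyl aldehyde F2, and TBSOTf/Et3N gives the siloxydiene F3. Bu3SnH/AIBN regenerates the C6 radical from the C–Se bond under conditions chosen for the ring B closure alone. The fallback comes back to the route at 15, which the DDQ stage of step 10 converts into 16.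

Step 6. The phosphine may add to the electron-poor enone, or the secondary (Z)-allylic alcohol may react by SN2′ displacement or elimination, so that the configuration at the ether carbon is eroded. The fallback sets out from 4 and makes the ether bond at the vinylic carbon instead of the carbinol carbon. (R)-But-3-yn-2-ol is taken through the chemistry of steps 3 to 5 to (R)-hex-3-yne-2,6-diol F4, (R,Z)-hex-3-ene-2,6-diol F5 and (R,Z)-6-iodohex-3-en-2-ol F6. F6 is then condensed with enol 4 under acid catalysis (PPTS, PhH, azeotropic removal of water), an addition–elimination at the formyl carbon that retains the carbinol configuration. The fallback comes back to the route at 10.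

Step 11. Hydride may be delivered to the endo face of the C10 ketone, past the axial C1–C5 bond, giving the axial C10 alcohol. The fallback sets out from 16 and uses that epimer productively by inversion. The C10-epimeric diol F7 is silylated at the primary hydroxyl to the TBS ether F8. Mitsunobu reaction with chloroacetic acid (PPh3, DIAD) inverts C10 to give the chloroacetate F9, and thiourea/NaHCO3 in EtOH removes the chloroacetyl group selectively. The fallback comes back to the route at 18.

Further compounds
F1 | step 10 | spiro aldehyde with ring A closed and C6–H (either C6 epimer) | CC(C=O)[C@@H]1CC[C@H](/C=C/C)[C@]12CCC(C(=O)OCC[Si](C)(C)C)=CC2=O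
F2 | step 10 | tertiary α-phenylselanyl aldehyde (either C6 epimer) | O=CC(C)([Se]c1ccccc1)[C@@H]1CC[C@H](/C=C/C)[C@]12CCC(C(=O)OCC[Si](C)(C)C)=CC2=O
F3 | step 10 | TBS dienol ether of F2 | O=CC(C)([Se]c1ccccc1)[C@@H]1CC[C@H](/C=C/C)[C@]12CC=C(C(=O)OCC[Si](C)(C)C)C=C2O[Si](C)(C)C(C)(C)C
F4 | step 6 | (R)-hex-3-yne-2,6-diol | C[C@@H](O)C#CCCO
F5 | step 6 | (R,Z)-hex-3-ene-2,6-diol | C[C@@H](O)/C=C\CCO
F6 | step 6 | (R,Z)-6-iodohex-3-en-2-ol | C[C@@H](O)/C=C\CCI
F7 | step 11 | C10-epimeric diol (axial C10–OH) | C[C@@]1(CO)[C@H]2C[C@@]3([C@H](O)C=C2C(=O)OCC[Si](C)(C)C)[C@@H](/C=C/C)CC[C@@H]13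
F8 | step 11 | C6 CH2OTBS ether of F7 | C[C@@]1(CO[Si](C)(C)C(C)(C)C)[C@H]2C[C@@]3([C@H](O)C=C2C(=O)OCC[Si](C)(C)C)[C@@H](/C=C/C)CC[C@@H]13
F9 | step 11 | C10 chloroacetate with the target C10 configuration | C[C@@]1(CO[Si](C)(C)C(C)(C)C)[C@H]2C[C@@]3([C@@H](OC(=O)CCl)C=C2C(=O)OCC[Si](C)(C)C)[C@@H](/C=C/C)CC[C@@H]13
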